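The data come from a simulation on assumed constants, noise included.

0.0581 M of starting material is what the new flask keeps if its protic impurity takes one mole per mole, and my reckoning stands on that number.

| flask | starting material | protic impurity | remark | time |
|---|---|---|---|---|
| Monday's | 0.12 M (in portions, 4) | 0.0249 M | run made earlier; portions every 12 s |  |
| Wednesday's | 0.18 M (in portions, 4) | 0.0249 M | run made earlier; portions every 12 s |  |
| Sunday's | 0.083 M (in portions, 4) | 0.050 M | run made earlier; portions every 12 s |  |
| flask | 0.083 M (in portions, 4) | 0.0249 M | the portions of starting material follow each other after 12 s, the first at the start | 15 min |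

| Monday's: time / min | Monday's: product / % | Wednesday's: time / min | Wednesday's: product / % | Sunday's: time / min | Sunday's: product / % |
|---|---|---|---|---|---|
| 4.00 | 10.0 | 1.33 | 8.5 | 4.00 | 5.9 |
| 8.00 | 10.7 | 2.50 | 11.2 | 8.00 | 5.8 |
| 10.0 | 10.4 | 5.00 | 11.4 | 10.0 | 4.3 |
| 15.0 | 9.8 | 10.0 | 11.2 | 15.0 | 4.4 |
| 20.0 | 10.3 | 20.0 | 11.3 | 20.0 | 5.1 |

(standard deviation of a reading: 0.5 percentage points)

1. the product standing at 15 min, as a percentage of the starting material charged
2. amount of product if the flask were left three thousand times as long, in percent of the starting material charged

I turn each plateau into a concentration and divide it by the charge of starting material minus the charge of protic impurity. Monday's run gives 0.129, Wednesday's 0.131 without its first reading, which is lower than the next, and Sunday's 0.128. Their mean, 0.129, is the survivor share: plateau product per mole of starting material that the impurity leaves. In powers of ten, from Sunday's run to Wednesday's, survivors rise by 0.672 and product by 0.681.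

The ledger for the new flask, with protic impurity as limiting reagent of the quench:

c(starting material) charged: 0.083 M
taken by protic impurity: 0.0249 M
survivors: 0.0581 M
to product, survivors × 0.129: 0.00752 M
survivors not product: 0.0506 M

So I expect 9.06 % of the charge at 15 min, later than Wednesday's plateau began. I carry the same figure to the long wait, but the readings stop at 20.0 min, so that is an extrapolation.

The forecast says 9.1 % and, for the long wait, 9.1 %: “about 13% of what survives becomes product before things stop”.

The flask gives 9.07 % and 9.07 %.

    starting material + protic impurity → quenched substrate (k = 2.19 L mol⁻¹ s⁻¹)
    intermediate A ⇌ intermediate B (K = 1.10, k = 0.0415 s⁻¹)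
    intermediate C ⇌ product (k = 0.0504 s⁻¹)
    intermediate A ⇌ product (K = 0.873, k = 0.00906 s⁻¹)
    starting material ⇌ intermediate C (K = 0.318, k = 0.00917 s⁻¹)
    starting material ⇌ intermediate A (K = 0.350, k = 0.0863 s⁻¹)

In the new flask at 0.600 min, 20.6 % of the charged protic impurity still stood, with quenched substrate at 23.8 % and product at 3.11 % of the starting material charged. By 7.50 min that flask's impurity stood at 0 % and the survivors, in percent of the starting material charged, were shared among starting material 29.7 %, intermediate A 10.4 %, intermediate B 11.4 %, intermediate C 9.44 % and product 9.07 %, unchanged at 150 min.

A neighbour flask with 0.10 M of protic impurity has a survivor line of −0.0170 M, below zero, so the survivor share has no survivors to act on. It gives 0 % product, with 17 % of its impurity left.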